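**Plan**

- Numbering used throughout: C1 = CH2OAc, C2=C3 = side-chain olefin, C6 = carbinol carbon, C7 = quaternary lactone carbon, C10=C11 = ring olefin, C12 = lactone carbonyl.
- Retrosynthetic cuts, in order: the acetate C–O; the ring olefin C10=C11 (ring-closing Horner–Wadsworth–Emmons) and the ester bond O7–C12; the C7–CH3 bond; a temporary O6–C10 bond; the C6–C7 bond; the terminal olefin of geraniol.
- Enabling feature: the C6 carbinol sits next to oxygenated C7, and C7–C10 is a four-carbon run ending at the enoate β-carbon. This is a 2-furyl carbinol in disguise (C6 = carbinol carbon, C7–C10 = furan C2–C5), and its oxidative ring expansion gives a six-membered pyranone holding C6–O–C10.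
- Forward: geraniol → silyl ether → C6 aldehyde → furyl ketone → (R)-furyl carbinol → pyranone (temporary six-membered ring) → methyl acetal, olefin saturation, methyl addition, phosphonoacetylation → lactol → seven-membered lactone by olefination → desilylation → acetylation.
- Stereochemistry: C6 (R) from transfer hydrogenation with the (R,R)-TsDPEN ruthenium catalyst; C7 (S) from axial methyl addition to the chair oxanone, relayed from C6; C2=C3 (E) from geraniol; C10=C11 cis by ring constraint.

Key step: step 7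

Remark: the ring olefin has no descriptor in the target and can only be cis inside the seven-membered lactone, so it is left unmarked in the lactone SMILES; the anomeric centre is temporary and is drawn trans or left undefined. TBDPS = tert-butyldiphenylsilyl.

**Route**

Step 1
Reactants: 1 geraniol
Product: 2 tert-butyl{[(2E)-3,7-dimethylocta-2,6-dien-1-yl]oxy}diphenylsilane
Conditions: TBDPSCl, imidazole, CH2Cl2, 0 °C → rt
Reagents that add atoms: tert-butyl(chloro)diphenylsilane, CC(C)(C)[Si](Cl)(c1ccccc1)c1ccccc1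
Why: Imidazole-promoted silylation of a primary allylic alcohol; the bulky TBDPS ether is chosen because it should outlast the periodic acid, Lewis acid and aqueous acid steps that follow.

Step 2
Reactants: 2 geranyl TBDPS ether
Product: 3 tert-butyl{[(2E)-5-(3,3-dimethyloxiran-2-yl)-3-methylpent-2-en-1-yl]oxy}diphenylsilane (racemic at the oxirane carbon)
Conditions: mCPBA (1.0 equiv), CH2Cl2, −20 → 0 °C
Reagents that add atoms: 3-chloroperoxybenzoic acid, OOC(=O)c1cccc(Cl)c1
Why: Prilezhaev epoxidation should pick the remote, more electron-rich 6,7-olefin because the 2,3-olefin is inductively deactivated by its allylic silyloxy group; the new centre is excised in step 3.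

Step 3
Reactants: 3 terminal epoxide
Product: 5 (E)-6-(tert-butyldiphenylsilyloxy)-4-methylhex-4-enal, via vicinal diol 4 (not isolated)
Conditions: H5IO6, THF/Et2O, 0 °C
Reagents that add atoms: none
Why: Periodic acid hydrates the epoxide (water enters at the tertiary carbon and later leaves in the acetone) and then effects Malaprade glycol cleavage, which frees the C6 aldehyde without touching the remaining trisubstituted olefin.

Step 4
Reactants: 5 aldehyde; 6 furan
Product: 8 rac-(E)-6-(tert-butyldiphenylsilyloxy)-1-(furan-2-yl)-4-methylhex-4-en-1-ol, via 2-furyllithium 7 (not isolated)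
Conditions: n-BuLi, THF, 0 °C (lithiation of 6); then 5, −78 °C; then H2O
Reagents that add atoms: none
Why: α-Lithiation of furan followed by organolithium 1,2-addition to the aldehyde forms the C6–C7 bond; the carbinol is deliberately racemic because C6 is set after oxidation.

Step 5
Reactants: 8 racemic furyl carbinol
Product: 9 (E)-6-(tert-butyldiphenylsilyloxy)-1-(furan-2-yl)-4-methylhex-4-en-1-one
Conditions: activated MnO2 (excess), CH2Cl2, rt
Reagents that add atoms: none
Why: MnO2 oxidation of a furfuryl (benzylic-type) alcohol to the 2-acylfuran under neutral conditions, with no other oxidisable hydroxyl present.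

Step 6
Reactants: 9 furyl ketone
Product: 10 (1R,4E)-6-(tert-butyldiphenylsilyloxy)-1-(furan-2-yl)-4-methylhex-4-en-1-ol
Conditions: RuCl[(R,R)-TsDPEN](p-cymene) (1 mol %), HCO2H/Et3N (5:2), rt
Reagents that add atoms: none
Why: Noyori asymmetric transfer hydrogenation of a heteroaryl alkyl ketone; the (R,R) ligand should deliver hydride to the face that places the furan next to the η6-arene (CH/π contact), setting C6 as R, and isolated olefins are not reduced.

Step 7
Reactants: 10 (R)-furyl carbinol
Product: 12 (2R,6S)-2-[(E)-5-(tert-butyldiphenylsilyloxy)-3-methylpent-3-enyl]-6-hydroxy-2H-pyran-3(6H)-one (trans anomer drawn), via cis-enedione 11 (not isolated)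
Conditions: NBS (1.05 equiv), NaHCO3, NaOAc, THF/H2O (4:1), 0 °C
Reagents that add atoms: water, O
Why: Electrophilic bromine attacks the free α-position of the furan, water adds across the ring, and the resulting 2,5-dioxygenated dihydrofuran collapses with loss of bromide to the (Z)-4-oxo-enal 11, whose C6 hydroxyl then adds to the C10 aldehyde. The closest known reaction type is the Achmatowicz rearrangement of 2-furyl carbinols to 6-hydroxy-2H-pyran-3(6H)-ones. The six-membered ring closes by 6-exo-trig hemiacetalisation of O6 onto C10, which creates the temporary O6–C10 bond and leaves C7 as the ring ketone. The only new stereocentre is the lactol carbon C10; it is under thermodynamic (anomeric) control, should favour the trans anomer with axial hydroxyl, and is erased later. The step needs oxidation of the furan in preference to the C2=C3 olefin, which the far greater nucleophilicity of the furan and the inductive deactivation of that olefin by its allylic silyloxy group should secure at 0 °C with one equivalent of NBS. It also needs C6 to stay intact, which should hold because no bond to C6 is broken and the bicarbonate/acetate buffer keeps the new α-oxy ketone from enolising.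

Step 8
Reactants: 12 pyranone lactol
Product: 13 (2R,6S)-2-[(E)-5-(tert-butyldiphenylsilyloxy)-3-methylpent-3-enyl]-6-methoxy-2H-pyran-3(6H)-one
Conditions: HC(OMe)3, BF3·OEt2 (cat.), Et2O, 0 °C
Reagents that add atoms: trimethyl orthoformate, COC(OC)OC
Why: Acid-catalysed acetalisation of the lactol through the pyranyl oxocarbenium ion (Fischer-type glycosidation with orthoformate as methanol source and water scavenger); the anomeric effect should favour the trans, axial methoxy anomer, and the acetal masks C10 against the Grignard reagent.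

Step 9
Reactants: 13 enone acetal
Product: 14 (2R,6S)-2-[(E)-5-(tert-butyldiphenylsilyloxy)-3-methylpent-3-enyl]-6-methoxyoxan-3-one
Conditions: H2 (1 atm), RhCl(PPh3)3 (5 mol %), benzene, rt
Reagents that add atoms: none
Why: Homogeneous hydrogenation with Wilkinson's catalyst should saturate the unhindered cis-disubstituted enone olefin C8=C9 and leave the trisubstituted olefin, the ketone and the allylic silyl ether alone, as in the selective 1,2-saturation of steroidal 1,4-dien-3-ones.

Step 10
Reactants: 14 oxanone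
Product: 15 (2R,3S,6S)-2-[(E)-5-(tert-butyldiphenylsilyloxy)-3-methylpent-3-enyl]-6-methoxy-3-methyloxan-3-ol
Conditions: MeMgBr (3 M in Et2O), toluene, −78 °C; then H2O
Reagents that add atoms: methylmagnesium bromide, C[Mg]Br
Why: Grignard 1,2-addition in which, on the chair with the C6 side chain equatorial, methyl should enter axially at C7 because that path meets no syn-axial hydrogen at the ring oxygen and avoids eclipsing the axial hydrogens at C6 and C8, as known for MeMgBr additions to 2-substituted oxan-3-ones in toluene; this places methyl cis to the side chain and sets C7 as S.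

Step 11
Reactants: 16 triethyl phosphonoacetate; 17 5-bromo-2-methylpent-2-ene
Product: 19 ethyl 2-(diethoxyphosphoryl)-6-methylhept-5-enoate (racemic), via sodium phosphonate 18 (not isolated)
Conditions: NaH, DMF, 0 °C; then 17, NaI (cat.), 60 °C
Reagents that add atoms: none
Why: SN2 C-alkylation of the stabilised phosphonoacetate anion with a primary bromide under iodide catalysis; the new centre is racemic and becomes sp2 in step 15.

Step 12
Reactants: 19 phosphono ester
Product: 20 2-(diethoxyphosphoryl)-6-methylhept-5-enoic acid (racemic)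
Conditions: NaOH (1.05 equiv), EtOH/H2O, rt; then aq HCl to pH 2
Reagents that add atoms: sodium hydroxide, [Na+].[OH-]
Why: Saponification of the carboxylic ethyl ester, which is hydrolysed much faster than the phosphonate diethyl esters by dilute hydroxide at room temperature.

Step 13
Reactants: 15 tertiary alcohol; 20 phosphono acid
Product: 21 (2R,3S,6S)-2-[(E)-5-(tert-butyldiphenylsilyloxy)-3-methylpent-3-enyl]-6-methoxy-3-methyloxan-3-yl 2-(diethoxyphosphoryl)-6-methylhept-5-enoate (epimers at the phosphonate carbon)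
Conditions: DCC, DMAP, CH2Cl2, 0 °C → rt
Reagents that add atoms: none
Why: Steglich esterification in which the DCC-activated α-phosphono acid reacts through a phosphonoketene that can capture a hindered tertiary alcohol; with O6 tied up as the ring oxygen, the C7 hydroxyl is the only acylation site.

Step 14
Reactants: 21 phosphonoacetate acetal
Product: 22 (2R,3S)-2-[(E)-5-(tert-butyldiphenylsilyloxy)-3-methylpent-3-enyl]-6-hydroxy-3-methyloxan-3-yl 2-(diethoxyphosphoryl)-6-methylhept-5-enoate (anomer mixture)
Conditions: AcOH/THF/H2O (3:1:1), 40 °C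
Reagents that add atoms: water, O
Why: Mild acid hydrolysis of a 2-alkoxyoxane (THP-type) acetal, which should be fast under conditions that spare the TBDPS ether, the tertiary ester, the phosphonate and the olefins.

Step 15
Reactants: 22 lactol phosphonate
Product: 24 (7S)-7-[(1R,4E)-6-(tert-butyldiphenylsilyloxy)-1-hydroxy-4-methylhex-4-en-1-yl]-7-methyl-3-(4-methylpent-3-en-1-yl)-6,7-dihydrooxepin-2(5H)-one, via open hydroxy aldehyde 23 (not isolated)
Conditions: LiCl, DBU, MeCN (0.005 M), 0 °C → rt
Reagents that add atoms: none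
Why: Intramolecular Horner–Wadsworth–Emmons olefination under Masamune–Roush conditions on the aldehyde released from the lactol by ring–chain tautomerism closes the seven-membered lactone at C10=C11 (the ring forces the cis olefin) and frees the C6 hydroxyl; the mild amine base holds the phosphonate as its lithium-chelated enolate, which should disfavour acyl migration to O6, and high dilution suppresses oligomerisation.

Step 16
Reactants: 24 silyl lactone
Product: 25 (7S)-7-[(1R,4E)-1,6-dihydroxy-4-methylhex-4-en-1-yl]-7-methyl-3-(4-methylpent-3-en-1-yl)-6,7-dihydrooxepin-2(5H)-one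
Conditions: HF·pyridine, pyridine, THF, 0 °C → rt
Reagents that add atoms: none
Why: Fluoride cleavage of the primary silyl ether under buffered, non-basic conditions, chosen to avoid base-promoted translactonisation or conjugate addition of the C6 hydroxyl.

Step 17
Reactants: 25 diol lactone
Product: 26 (2E,6R)-6-hydroxy-3-methyl-6-[(2S)-2-methyl-6-(4-methylpent-3-en-1-yl)-7-oxo-2,3,4,7-tetrahydrooxepin-2-yl]hex-2-en-1-yl acetate (target)
Conditions: Ac2O (1.1 equiv), pyridine, CH2Cl2, 0 °C
Reagents that add atoms: acetic anhydride, CC(=O)OC(C)=O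
Why: Selective acetylation of the primary allylic alcohol; the secondary C6 hydroxyl is flanked by the fully substituted C7 and should react far more slowly without DMAP at 0 °C.

**Compound list**

1 | geraniol | CC(C)=CCC/C(C)=C/CO | starting material
2 | tert-butyl{[(2E)-3,7-dimethylocta-2,6-dien-1-yl]oxy}diphenylsilane | CC(C)=CCC/C(C)=C/CO[Si](c1ccccc1)(c1ccccc1)C(C)(C)C | intermediate
3 | tert-butyl{[(2E)-5-(3,3-dimethyloxiran-2-yl)-3-methylpent-2-en-1-yl]oxy}diphenylsilane (racemic) | CC1(C)OC1CC/C(C)=C/CO[Si](c1ccccc1)(c1ccccc1)C(C)(C)C | intermediate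
4 | (E)-8-(tert-butyldiphenylsilyloxy)-2,6-dimethyloct-6-ene-2,3-diol (racemic) | CC(C)(O)C(O)CC/C(C)=C/CO[Si](c1ccccc1)(c1ccccc1)C(C)(C)C | intermediate (not isolated)
5 | (E)-6-(tert-butyldiphenylsilyloxy)-4-methylhex-4-enal | O=CCC/C(C)=C/CO[Si](c1ccccc1)(c1ccccc1)C(C)(C)C | intermediate
6 | furan | c1ccoc1 | starting material
7 | 2-furyllithium | [Li]c1ccco1 | intermediate (not isolated)
8 | rac-(E)-6-(tert-butyldiphenylsilyloxy)-1-(furan-2-yl)-4-methylhex-4-en-1-ol | CC(C)(C)[Si](c1ccccc1)(c1ccccc1)OC/C=C(\C)CCC(O)c1ccco1 | intermediate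
9 | (E)-6-(tert-butyldiphenylsilyloxy)-1-(furan-2-yl)-4-methylhex-4-en-1-one | CC(C)(C)[Si](c1ccccc1)(c1ccccc1)OC/C=C(\C)CCC(=O)c1ccco1 | intermediate
10 | (1R,4E)-6-(tert-butyldiphenylsilyloxy)-1-(furan-2-yl)-4-methylhex-4-en-1-ol | CC(C)(C)[Si](c1ccccc1)(c1ccccc1)OC/C=C(\C)CC[C@@H](O)c1ccco1 | intermediate
11 | (2Z,5R,8E)-10-(tert-butyldiphenylsilyloxy)-5-hydroxy-8-methyl-4-oxodeca-2,8-dienal | CC(C)(C)[Si](c1ccccc1)(c1ccccc1)OC/C=C(\C)CC[C@@H](O)C(=O)/C=C\C=O | intermediate (not isolated)
12 | (2R,6S)-2-[(E)-5-(tert-butyldiphenylsilyloxy)-3-methylpent-3-enyl]-6-hydroxy-2H-pyran-3(6H)-one (trans anomer drawn) | CC(C)(C)[Si](c1ccccc1)(c1ccccc1)OC/C=C(\C)CC[C@H]1O[C@H](O)C=CC1=O | intermediate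
13 | (2R,6S)-2-[(E)-5-(tert-butyldiphenylsilyloxy)-3-methylpent-3-enyl]-6-methoxy-2H-pyran-3(6H)-one | CC(C)(C)[Si](c1ccccc1)(c1ccccc1)OC/C=C(\C)CC[C@H]1O[C@H](OC)C=CC1=O | intermediate
14 | (2R,6S)-2-[(E)-5-(tert-butyldiphenylsilyloxy)-3-methylpent-3-enyl]-6-methoxyoxan-3-one | CC(C)(C)[Si](c1ccccc1)(c1ccccc1)OC/C=C(\C)CC[C@H]1O[C@H](OC)CCC1=O | intermediate
15 | (2R,3S,6S)-2-[(E)-5-(tert-butyldiphenylsilyloxy)-3-methylpent-3-enyl]-6-methoxy-3-methyloxan-3-ol | CC(C)(C)[Si](c1ccccc1)(c1ccccc1)OC/C=C(\C)CC[C@H]1O[C@H](OC)CC[C@]1(C)O | intermediate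
16 | triethyl phosphonoacetate | CCOC(=O)CP(=O)(OCC)OCC | starting material
17 | 5-bromo-2-methylpent-2-ene | CC(C)=CCCBr | starting material
18 | sodium salt of triethyl phosphonoacetate | CCOC(=O)[CH-]P(=O)(OCC)OCC.[Na+] | intermediate (not isolated)
19 | ethyl 2-(diethoxyphosphoryl)-6-methylhept-5-enoate (racemic) | CCOC(=O)C(CCC=C(C)C)P(=O)(OCC)OCC | intermediate
20 | 2-(diethoxyphosphoryl)-6-methylhept-5-enoic acid (racemic) | OC(=O)C(CCC=C(C)C)P(=O)(OCC)OCC | intermediate
21 | (2R,3S,6S)-2-[(E)-5-(tert-butyldiphenylsilyloxy)-3-methylpent-3-enyl]-6-methoxy-3-methyloxan-3-yl 2-(diethoxyphosphoryl)-6-methylhept-5-enoate | CC(C)(C)[Si](c1ccccc1)(c1ccccc1)OC/C=C(\C)CC[C@H]1O[C@H](OC)CC[C@]1(C)OC(=O)C(CCC=C(C)C)P(=O)(OCC)OCC | intermediate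
22 | (2R,3S)-2-[(E)-5-(tert-butyldiphenylsilyloxy)-3-methylpent-3-enyl]-6-hydroxy-3-methyloxan-3-yl 2-(diethoxyphosphoryl)-6-methylhept-5-enoate (anomer mixture) | CC(C)(C)[Si](c1ccccc1)(c1ccccc1)OC/C=C(\C)CC[C@H]1OC(O)CC[C@]1(C)OC(=O)C(CCC=C(C)C)P(=O)(OCC)OCC | intermediate
23 | (4S,5R,8E)-10-(tert-butyldiphenylsilyloxy)-5-hydroxy-4,8-dimethyl-1-oxodec-8-en-4-yl 2-(diethoxyphosphoryl)-6-methylhept-5-enoate | CC(C)(C)[Si](c1ccccc1)(c1ccccc1)OC/C=C(\C)CC[C@@H](O)[C@](C)(CCC=O)OC(=O)C(CCC=C(C)C)P(=O)(OCC)OCC | intermediate (not isolated)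
24 | (7S)-7-[(1R,4E)-6-(tert-butyldiphenylsilyloxy)-1-hydroxy-4-methylhex-4-en-1-yl]-7-methyl-3-(4-methylpent-3-en-1-yl)-6,7-dihydrooxepin-2(5H)-one | CC(C)(C)[Si](c1ccccc1)(c1ccccc1)OC/C=C(\C)CC[C@@H](O)[C@]1(C)CCC=C(CCC=C(C)C)C(=O)O1 | intermediate
25 | (7S)-7-[(1R,4E)-1,6-dihydroxy-4-methylhex-4-en-1-yl]-7-methyl-3-(4-methylpent-3-en-1-yl)-6,7-dihydrooxepin-2(5H)-one | OC/C=C(\C)CC[C@@H](O)[C@]1(C)CCC=C(CCC=C(C)C)C(=O)O1 | intermediate
26 | (2E,6R)-6-hydroxy-3-methyl-6-[(2S)-2-methyl-6-(4-methylpent-3-en-1-yl)-7-oxo-2,3,4,7-tetrahydrooxepin-2-yl]hex-2-en-1-yl acetate | CC(=O)OC/C=C(\C)CC[C@@H](O)[C@]1(C)CCC=C(CCC=C(C)C)C(=O)O1 | target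

**Step count and risks**

Total step count: 17. Longest linear sequence: 15 steps (steps 1–10 and 13–17, geraniol to target); steps 11–12 prepare the phosphono acid.

Steps most likely to fail:

1. Step 15 (ring-closing olefination from the lactol). The lactol may open too slowly for the olefination to keep pace. The phosphonoacyl group may migrate from O7 to the freed O6. The liberated C6 hydroxyl may add back to C10 of the new enoate (oxa-Michael), or the chain may oligomerise. The fallback replaces the olefination by ring-closing metathesis with O6 protected; it sets out from 15 (and 19 for the acid) and returns at 25. Aqueous AcOH hydrolysis of 15 should give (2R,3S)-2-[(E)-5-(tert-butyldiphenylsilyloxy)-3-methylpent-3-enyl]-3-methyloxane-3,6-diol F1. Wittig methylenation with Ph3P=CH2 in THF opens the lactol to (2E,6R,7S)-1-(tert-butyldiphenylsilyloxy)-3,7-dimethylundeca-2,10-diene-6,7-diol F2. TESCl and imidazole silylate only the secondary hydroxyl to give the 6-O-triethylsilyl ether of that diol F3. In parallel, 19 is methylenated with aqueous formaldehyde and K2CO3 (Horner–Wadsworth–Emmons) to ethyl 6-methyl-2-methylidenehept-5-enoate F4, and LiOH saponification gives 6-methyl-2-methylidenehept-5-enoic acid F5. Yamaguchi esterification (2,4,6-trichlorobenzoyl chloride, Et3N, DMAP, toluene) of the tertiary hydroxyl of F3 with F5 gives the (6R,7S)-6-triethylsilyloxy undecadien-7-yl 2-methylidene ester F6. The second-generation Grubbs catalyst RuCl2(=CHPh)(H2IMes)(PCy3) in refluxing toluene at high dilution should close C10=C11 to the bis-silylated lactone (7S)-7-[(1R,4E)-6-(tert-butyldiphenylsilyloxy)-4-methyl-1-(triethylsilyloxy)hex-4-en-1-yl]-7-methyl-3-(4-methylpent-3-en-1-yl)-6,7-dihydrooxepin-2(5H)-one F7. HF·pyridine then removes both silyl groups and delivers 25.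

2. Step 10 (methyl addition at C7). Facial selectivity may be poor, with equatorial attack giving the C7 epimer, and the Grignard reagent may enolise the ketone and erode C6. The fallback moves the methyl addition to the enone stage; it sets out from 13 and returns at 15. MeLi with CeCl3 in THF at −78 °C should add 1,2 to the enone, where the axial path at C7 is flanked only by the ring oxygen and the sp2 carbon C9 and the organocerium reagent does not enolise, to give (2R,3S,6S)-2-[(E)-5-(tert-butyldiphenylsilyloxy)-3-methylpent-3-enyl]-6-methoxy-3-methyl-3,6-dihydro-2H-pyran-3-ol F8. Diimide from 2-nitrobenzenesulfonylhydrazide and Et3N then saturates the cis-disubstituted ring olefin in preference to the trisubstituted side-chain olefin and gives 15.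

3. Step 13 (acylation of the tertiary C7 hydroxyl). Acylation of the hindered alcohol may be sluggish, so that the activated acid is diverted to N-acylurea or ketene dimers. The fallback builds the phosphonate on a small ester; it sets out from 15 and returns at 21. Bromoacetyl bromide and pyridine in CH2Cl2 at 0 °C should acylate the tertiary hydroxyl to (2R,3S,6S)-2-[(E)-5-(tert-butyldiphenylsilyloxy)-3-methylpent-3-enyl]-6-methoxy-3-methyloxan-3-yl bromoacetate F9. A Michaelis–Arbuzov reaction with P(OEt)3 at 100 °C gives the corresponding (diethoxyphosphoryl)acetate F10. Deprotonation with NaH in DMF and alkylation with 17 (NaI catalysis) gives 21.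

Further compounds
F1 | step 15 | (2R,3S)-2-[(E)-5-(tert-butyldiphenylsilyloxy)-3-methylpent-3-enyl]-3-methyloxane-3,6-diol | CC(C)(C)[Si](c1ccccc1)(c1ccccc1)OC/C=C(\C)CC[C@H]1OC(O)CC[C@]1(C)O
F2 | step 15 | (2E,6R,7S)-1-(tert-butyldiphenylsilyloxy)-3,7-dimethylundeca-2,10-diene-6,7-diol | CC(C)(C)[Si](c1ccccc1)(c1ccccc1)OC/C=C(\C)CC[C@@H](O)[C@@](C)(O)CCC=C
F3 | step 15 | (2E,6R,7S)-1-(tert-butyldiphenylsilyloxy)-3,7-dimethyl-6-(triethylsilyloxy)undeca-2,10-dien-7-ol | CC(C)(C)[Si](c1ccccc1)(c1ccccc1)OC/C=C(\C)CC[C@@H](O[Si](CC)(CC)CC)[C@@](C)(O)CCC=C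
F4 | step 15 | ethyl 6-methyl-2-methylidenehept-5-enoate | CCOC(=O)C(=C)CCC=C(C)C
F5 | step 15 | 6-methyl-2-methylidenehept-5-enoic acid | OC(=O)C(=C)CCC=C(C)C
F6 | step 15 | (2E,6R,7S)-1-(tert-butyldiphenylsilyloxy)-3,7-dimethyl-6-(triethylsilyloxy)undeca-2,10-dien-7-yl 6-methyl-2-methylidenehept-5-enoate | CC(C)(C)[Si](c1ccccc1)(c1ccccc1)OC/C=C(\C)CC[C@@H](O[Si](CC)(CC)CC)[C@](C)(CCC=C)OC(=O)C(=C)CCC=C(C)C
F7 | step 15 | (7S)-7-[(1R,4E)-6-(tert-butyldiphenylsilyloxy)-4-methyl-1-(triethylsilyloxy)hex-4-en-1-yl]-7-methyl-3-(4-methylpent-3-en-1-yl)-6,7-dihydrooxepin-2(5H)-one | CC(C)(C)[Si](c1ccccc1)(c1ccccc1)OC/C=C(\C)CC[C@@H](O[Si](CC)(CC)CC)[C@]1(C)CCC=C(CCC=C(C)C)C(=O)O1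
F8 | step 10 | (2R,3S,6S)-2-[(E)-5-(tert-butyldiphenylsilyloxy)-3-methylpent-3-enyl]-6-methoxy-3-methyl-3,6-dihydro-2H-pyran-3-ol | CC(C)(C)[Si](c1ccccc1)(c1ccccc1)OC/C=C(\C)CC[C@H]1O[C@H](OC)C=C[C@]1(C)O
F9 | step 13 | (2R,3S,6S)-2-[(E)-5-(tert-butyldiphenylsilyloxy)-3-methylpent-3-enyl]-6-methoxy-3-methyloxan-3-yl bromoacetate | CC(C)(C)[Si](c1ccccc1)(c1ccccc1)OC/C=C(\C)CC[C@H]1O[C@H](OC)CC[C@]1(C)OC(=O)CBr
F10 | step 13 | (2R,3S,6S)-2-[(E)-5-(tert-butyldiphenylsilyloxy)-3-methylpent-3-enyl]-6-methoxy-3-methyloxan-3-yl (diethoxyphosphoryl)acetate | CC(C)(C)[Si](c1ccccc1)(c1ccccc1)OC/C=C(\C)CC[C@H]1O[C@H](OC)CC[C@]1(C)OC(=O)CP(=O)(OCC)OCC
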